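**Plan**

1. Locants: ring A = C1–C5 and C10, ring B = C5–C10 (C4 = CMe2, C5 = fusion CH, C10 = fusion C–CH3, C8=C9 ring alkene); chain C11–C17 (methyl on C13, stereocenter C17), ester carbon C18.
2. Retrosynthetic cuts, in order: the O-methyl group and the C18 oxidation level; C14–C15 (alkenyl–alkenyl coupling); C9–C11 (alkyl–enol triflate coupling); C3–C4 (radical ring closure); C10–C1 and C10–CH3 (enolate alkylations).
3. Forward: ring B is (R)-carvone; C10 is made quaternary by methylation and then 2-sulfonylallylation; ring A closes when an H atom is delivered to the isopropenyl CH2 and the tertiary C4 radical adds to C3; the C9 carbonyl becomes an enol triflate that takes a four-carbon alkyne unit, which is carboaluminated and coupled with a C15–C18 vinyl iodide.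
4. Enabling feature: the gem-dimethyl carbon C4 of ring A lies next to the fusion CH C5, so C4 with one methyl is the isopropenyl group of carvone; C4 and C3 (β-carbon of a vinyl sulfone) are both acceptor carbons in polar terms and are joined through a radical.
5. Stereochemistry: C5 from (R)-carvone; C10 by alkylation anti to the isopropenyl group; C17 from methyl (S)-3-hydroxy-2-methylpropanoate; 13E from syn-carboalumination and 15E from Takai olefination, both kept in the coupling.
6. Helpers: the phenylsulfonyl group at C2 (removed reductively in step 8) and the C9 carbonyl (consumed as the enol triflate).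

Key step: step 5

Remark on the chemistry: 6 is drawn as its expected major trans isomer (both C6 epimers give the same enolate in step 4); 9, 10, 11 and 14 (and the fallback compounds F2, F3 and F4) are expected as mixtures of epimers at the sulfonyl carbon C2, drawn without configuration there, and step 8 removes that center.

**Route**

Step 1
Reactants: 1 phenyl vinyl sulfone
Product: 2 2-(phenylsulfonyl)prop-2-en-1-ol
Conditions: aq. CH2O (37 %), DABCO (1 equiv), THF, rt
Reagents that add atoms: formaldehyde, C=O
Why: Morita–Baylis–Hillman hydroxymethylation, in which DABCO adds to the vinyl sulfone, the α-sulfonyl carbanion is trapped by formaldehyde and DABCO is eliminated; no stereocenter is formed.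

Step 2
Reactants: 2 2-(phenylsulfonyl)prop-2-en-1-ol
Product: 3 3-bromo-2-(phenylsulfonyl)prop-1-ene
Conditions: PBr3 (0.4 equiv), Et2O, 0 °C
Reagents that add atoms: phosphorus tribromide, BrP(Br)Br
Why: Bromination of a primary allylic alcohol with PBr3, where SN2 and SN2′ displacement lead to the same constitution.

Step 3
Reactants: 4 (R)-(−)-carvone
Product: 6 (5R,6S)-2,6-dimethyl-5-(prop-1-en-2-yl)cyclohex-2-en-1-one (trans-6-methylcarvone), via lithium dienolate 5 (not isolated)
Conditions: LiN(iPr)2 (LDA), THF, −78 °C; then MeI, −78 → 0 °C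
Reagents that add atoms: iodomethane, CI
Why: Kinetic α′-deprotonation of the cross-conjugated enone and SN2 methylation of the dienolate, expected mainly anti to the isopropenyl group; the C6 configuration is of no consequence because C6 becomes planar again in step 4.

Step 4
Reactants: 6 trans-6-methylcarvone; 3 3-bromo-2-(phenylsulfonyl)prop-1-ene
Product: 8 (5S,6S)-2,6-dimethyl-6-[2-(phenylsulfonyl)prop-2-en-1-yl]-5-(prop-1-en-2-yl)cyclohex-2-en-1-one, via lithium enolate 7 (not isolated)
Conditions: LiN(iPr)2, THF, −78 → −20 °C; then 3, −78 °C → rt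
Reagents that add atoms: none
Why: Enolate alkylation with an activated allylic bromide creates the quaternary C10, and the electrophile should enter on the enolate face anti to the neighbouring isopropenyl group at C5, which places the C1 chain trans to C4 and the methyl cis to it, as the trans ring fusion requires.

Step 5
Reactants: 8 the doubly alkylated carvone
Product: 9 (4aS,8aS)-2,5,5,8a-tetramethyl-7-(phenylsulfonyl)-4a,5,6,7,8,8a-hexahydronaphthalen-1(4H)-one
Conditions: Fe(acac)3 (30 mol %), PhSiH3 (2.5 equiv), EtOH/HOCH2CH2OH 5:1, 0.01 M, 60 °C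
Reagents that add atoms: none
Why: H-atom transfer from the iron hydride formed from Fe(acac)3 and PhSiH3 to the CH2 terminus of the isopropenyl group makes the second C4 methyl and a tertiary C4 radical, which adds to C3, the unsubstituted β-carbon of the vinyl sulfone, and the resulting α-sulfonyl C2 radical is reduced by divalent iron and protonated by ethanol. The closest known reaction type is the iron-hydride-initiated reductive olefin coupling (radical conjugate addition of an unactivated alkene to an electron-poor alkene), here intramolecular and uniting two carbons that are both acceptor sites in polar terms. Ring A closes in the 6-endo-trig mode, which should be favoured over 5-exo attack at C2 because C3 is unsubstituted and β to the sulfone. The only new stereocenter is C2, which is not controlled and is removed in step 8, while the trans ring fusion is already fixed by C5 and C10, whose substituents C4 and C1 are trans-diequatorial on ring B and therefore within bonding distance. The step needs H-atom transfer to the electron-rich isopropenyl alkene in preference to the electron-poor vinyl sulfone and enone, which the polarity of the iron hydride and high dilution should secure; attack of the C4 radical on the enone is excluded because it would form a four-membered ring.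

Step 6
Reactants: 9 the bicyclic enone sulfone
Product: 11 (4aS,8aS)-2,5,5,8a-tetramethyl-7-(phenylsulfonyl)-3,4,4a,5,6,7,8,8a-octahydronaphthalen-1-yl trifluoromethanesulfonate, via lithium enolate 10 (not isolated)
Conditions: LiBH(sBu)3 (L-Selectride, 1.1 equiv), THF, −78 °C; then PhNTf2, −78 → 0 °C
Reagents that add atoms: N-phenylbis(trifluoromethanesulfonimide), O=S(=O)(N(c1ccccc1)S(=O)(=O)C(F)(F)F)C(F)(F)F
Why: Conjugate hydride reduction (1,2-attack is blocked by the quaternary C10) gives the C8=C9 enolate regiospecifically, and O-triflation traps it as the tetrasubstituted enol triflate; C8 is sp2, so no stereocenter is set.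

Step 7
Reactants: 11 the enol triflate; 12 (4-bromobut-1-yn-1-yl)trimethylsilane
Product: 14 trimethyl{4-[(4aS,8aS)-2,5,5,8a-tetramethyl-7-(phenylsulfonyl)-3,4,4a,5,6,7,8,8a-octahydronaphthalen-1-yl]but-1-yn-1-yl}silane, via alkylzinc bromide 13 (not isolated)
Conditions: 12, Zn dust, LiCl, THF, 50 °C; then 11, PdCl2(dppf) (5 mol %), THF/NMP, 60 °C
Reagents that add atoms: none
Why: Negishi sp3–sp2 coupling of a primary alkylzinc bromide with an enol triflate forms C9–C11, the wide-bite-angle dppf ligand favouring reductive elimination over β-hydride elimination, and sulfone and silylalkyne are inert to the organozinc.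

Step 8
Reactants: 14 the coupled sulfone
Product: 16 4-[(4aS,8aS)-2,5,5,8a-tetramethyl-3,4,4a,5,6,7,8,8a-octahydronaphthalen-1-yl]but-1-yne, via silylalkyne 15 (not isolated)
Conditions: Na/Hg (6 % Na), Na2HPO4, MeOH/THF, −20 °C → rt; then K2CO3, MeOH, rt
Reagents that add atoms: none
Why: Reductive desulfonylation by electron transfer cleaves the C2–S bond and methanol protonates the carbanion, which erases the helper group and the C2 center, and carbonate-mediated methanolysis then frees the terminal alkyne.

Step 9
Reactants: 17 methyl (S)-3-hydroxy-2-methylpropanoate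
Product: 18 methyl (S)-3-[(tert-butyldimethylsilyl)oxy]-2-methylpropanoate
Conditions: TBSCl, imidazole, CH2Cl2, 0 °C → rt
Reagents that add atoms: tert-butyldimethylsilyl chloride, CC(C)(C)[Si](C)(C)Cl
Why: Standard silylation of a primary alcohol, which leaves the stereocenter untouched.

Step 10
Reactants: 18 the silyl ether ester
Product: 19 (S)-3-[(tert-butyldimethylsilyl)oxy]-2-methylpropanal
Conditions: iBu2AlH (1.05 equiv), CH2Cl2, −78 °C; MeOH, aq. potassium sodium tartrate
Reagents that add atoms: none
Why: Partial ester reduction should stop at the aldehyde because the tetrahedral aluminium hemiacetal persists at −78 °C, and the α-stereocenter should be retained at this temperature.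

Step 11
Reactants: 19 the aldehyde
Product: 20 (R,E)-tert-butyl[(4-iodo-2-methylbut-3-en-1-yl)oxy]dimethylsilane
Conditions: CrCl2 (6 equiv), CHI3 (2 equiv), THF/dioxane, 0 °C → rt
Reagents that add atoms: iodoform, IC(I)I
Why: Takai olefination through a geminal dichromium species should give the E-vinyl iodide under non-basic conditions that do not epimerize the α-center (the descriptor changes from S to R only through the priority rules).

Step 12
Reactants: 16 the terminal alkyne; 20 the vinyl iodide
Product: 22 tert-butyl{[(2R,3E,5E)-2,6-dimethyl-8-[(4aS,8aS)-2,5,5,8a-tetramethyl-3,4,4a,5,6,7,8,8a-octahydronaphthalen-1-yl]octa-3,5-dien-1-yl]oxy}dimethylsilane, via alkenylalane 21 (not isolated)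
Conditions: Me3Al (2.5 equiv), Cp2ZrCl2 (0.25 equiv), CH2Cl2, 0 °C → rt; evaporate, THF; then 20, Pd(PPh3)4 (5 mol %), ZnCl2 (1 equiv), rt
Reagents that add atoms: trimethylaluminium, C[Al](C)C
Why: Zirconium-catalysed syn-carboalumination puts methyl on C13 and aluminium on C14 cis to each other, which fixes 13E, and the palladium-catalysed, zinc-assisted Negishi alkenyl–alkenyl coupling forms C14–C15 with retention at both partners, the C17 center being remote from the reacting carbons.

Step 13
Reactants: 22 the silyl ether diene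
Product: 23 (2R,3E,5E)-2,6-dimethyl-8-[(4aS,8aS)-2,5,5,8a-tetramethyl-3,4,4a,5,6,7,8,8a-octahydronaphthalen-1-yl]octa-3,5-dien-1-ol
Conditions: Bu4NF, THF, 0 °C → rt
Reagents that add atoms: none
Why: Fluoride-induced cleavage of the silyl ether, which does not touch the diene or C17.

Step 14
Reactants: 23 the dienol
Product: 25 (2R,3E,5E)-2,6-dimethyl-8-[(4aS,8aS)-2,5,5,8a-tetramethyl-3,4,4a,5,6,7,8,8a-octahydronaphthalen-1-yl]octa-3,5-dienoic acid, via aldehyde 24 (not isolated)
Conditions: DMP (1,1,1-triacetoxy-1,1-dihydro-1,2-benziodoxol-3(1H)-one), NaHCO3, CH2Cl2, 0 °C; filter, concentrate cold; then NaClO2, NaH2PO4, 2-methyl-2-butene (large excess), tBuOH/H2O, 0 °C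
Reagents that add atoms: sodium chlorite, [Na+].[O-]Cl=O
Why: Periodinane oxidation followed at once by Pinnick chlorite oxidation keeps the medium non-basic throughout, so that C17 and the skipped diene should survive, with 2-methyl-2-butene scavenging hypochlorous acid.

Step 15
Reactants: 25 the dienoic acid
Product: 26 methyl (2R,3E,5E)-2,6-dimethyl-8-[(4aS,8aS)-2,5,5,8a-tetramethyl-3,4,4a,5,6,7,8,8a-octahydronaphthalen-1-yl]octa-3,5-dienoate (target)
Conditions: TMSCHN2, PhMe/MeOH 4:1, 0 °C
Reagents that add atoms: (trimethylsilyl)diazomethane, C[Si](C)(C)C=[N+]=[N-]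
Why: O-Methylation of the carboxylic acid by a diazomethane equivalent under neutral conditions, which avoids enolization at C17.

**Compound list**

1 | phenyl vinyl sulfone | C=CS(=O)(=O)c1ccccc1 | starting material
2 | 2-(phenylsulfonyl)prop-2-en-1-ol | OCC(=C)S(=O)(=O)c1ccccc1 | intermediate
3 | 3-bromo-2-(phenylsulfonyl)prop-1-ene | BrCC(=C)S(=O)(=O)c1ccccc1 | intermediate
4 | (R)-(−)-carvone | CC1=CC[C@H](CC1=O)C(C)=C | starting material
5 | lithium dienolate of (R)-carvone (O–C1=C6, C2=C3) | [Li+].[O-]C1=C[C@H](C(C)=C)CC=C1C | intermediate (not isolated)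
6 | (5R,6S)-2,6-dimethyl-5-(prop-1-en-2-yl)cyclohex-2-en-1-one (trans-6-methylcarvone) | O=C1C(C)=CC[C@@H](C(C)=C)[C@@H]1C | intermediate
7 | lithium enolate of 6 (O–C1=C6 tetrasubstituted) | [Li+].[O-]C1=C(C)[C@H](C(C)=C)CC=C1C | intermediate (not isolated)
8 | (5S,6S)-2,6-dimethyl-6-[2-(phenylsulfonyl)prop-2-en-1-yl]-5-(prop-1-en-2-yl)cyclohex-2-en-1-one (sulfonylallyl trans to isopropenyl) | O=C1C(C)=CC[C@@H](C(C)=C)[C@]1(C)CC(=C)S(=O)(=O)c2ccccc2 | intermediate
9 | (4aS,8aS)-2,5,5,8a-tetramethyl-7-(phenylsulfonyl)-4a,5,6,7,8,8a-hexahydronaphthalen-1(4H)-one (trans-fused; sulfonyl carbon as epimer mixture) | O=C1C(C)=CC[C@H]2C(C)(C)CC(S(=O)(=O)c3ccccc3)C[C@]12C | intermediate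
10 | lithium C8=C9 enolate from 9 | [Li+].[O-]C1=C(C)CC[C@H]2C(C)(C)CC(S(=O)(=O)c3ccccc3)C[C@]12C | intermediate (not isolated)
11 | (4aS,8aS)-2,5,5,8a-tetramethyl-7-(phenylsulfonyl)-3,4,4a,5,6,7,8,8a-octahydronaphthalen-1-yl trifluoromethanesulfonate | FC(F)(F)S(=O)(=O)OC1=C(C)CC[C@H]2C(C)(C)CC(S(=O)(=O)c3ccccc3)C[C@]12C | intermediate
12 | (4-bromobut-1-yn-1-yl)trimethylsilane | C[Si](C)(C)C#CCCBr | starting material
13 | [4-(trimethylsilyl)but-3-yn-1-yl]zinc bromide | C[Si](C)(C)C#CCC[Zn]Br | intermediate (not isolated)
14 | trimethyl{4-[(4aS,8aS)-2,5,5,8a-tetramethyl-7-(phenylsulfonyl)-3,4,4a,5,6,7,8,8a-octahydronaphthalen-1-yl]but-1-yn-1-yl}silane | C[Si](C)(C)C#CCCC1=C(C)CC[C@H]2C(C)(C)CC(S(=O)(=O)c3ccccc3)C[C@]12C | intermediate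
15 | trimethyl{4-[(4aS,8aS)-2,5,5,8a-tetramethyl-3,4,4a,5,6,7,8,8a-octahydronaphthalen-1-yl]but-1-yn-1-yl}silane | C[Si](C)(C)C#CCCC1=C(C)CC[C@H]2C(C)(C)CCC[C@]12C | intermediate (not isolated)
16 | 4-[(4aS,8aS)-2,5,5,8a-tetramethyl-3,4,4a,5,6,7,8,8a-octahydronaphthalen-1-yl]but-1-yne | C#CCCC1=C(C)CC[C@H]2C(C)(C)CCC[C@]12C | intermediate
17 | methyl (S)-3-hydroxy-2-methylpropanoate | OC[C@H](C)C(=O)OC | starting material
18 | methyl (S)-3-[(tert-butyldimethylsilyl)oxy]-2-methylpropanoate | CC(C)(C)[Si](C)(C)OC[C@H](C)C(=O)OC | intermediate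
19 | (S)-3-[(tert-butyldimethylsilyl)oxy]-2-methylpropanal | CC(C)(C)[Si](C)(C)OC[C@H](C)C=O | intermediate
20 | (R,E)-tert-butyl[(4-iodo-2-methylbut-3-en-1-yl)oxy]dimethylsilane | CC(C)(C)[Si](C)(C)OC[C@H](C)/C=C/I | intermediate
21 | (E)-alkenyldimethylalane from 16 (Al on C14 cis to the C13 methyl) | C[Al](C)/C=C(\C)CCC1=C(C)CC[C@H]2C(C)(C)CCC[C@]12C | intermediate (not isolated)
22 | tert-butyldimethylsilyl ether of 23 | CC(C)(C)[Si](C)(C)OC[C@H](C)/C=C/C=C(\C)CCC1=C(C)CC[C@H]2C(C)(C)CCC[C@]12C | intermediate
23 | (2R,3E,5E)-2,6-dimethyl-8-[(4aS,8aS)-2,5,5,8a-tetramethyl-3,4,4a,5,6,7,8,8a-octahydronaphthalen-1-yl]octa-3,5-dien-1-ol | OC[C@H](C)/C=C/C=C(\C)CCC1=C(C)CC[C@H]2C(C)(C)CCC[C@]12C | intermediate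
24 | (2R,3E,5E)-2,6-dimethyl-8-[(4aS,8aS)-2,5,5,8a-tetramethyl-3,4,4a,5,6,7,8,8a-octahydronaphthalen-1-yl]octa-3,5-dienal | O=C[C@H](C)/C=C/C=C(\C)CCC1=C(C)CC[C@H]2C(C)(C)CCC[C@]12C | intermediate (not isolated)
25 | (2R,3E,5E)-2,6-dimethyl-8-[(4aS,8aS)-2,5,5,8a-tetramethyl-3,4,4a,5,6,7,8,8a-octahydronaphthalen-1-yl]octa-3,5-dienoic acid | OC(=O)[C@H](C)/C=C/C=C(\C)CCC1=C(C)CC[C@H]2C(C)(C)CCC[C@]12C | intermediate
26 | methyl (2R,3E,5E)-2,6-dimethyl-8-[(4aS,8aS)-2,5,5,8a-tetramethyl-3,4,4a,5,6,7,8,8a-octahydronaphthalen-1-yl]octa-3,5-dienoate | COC(=O)[C@H](C)/C=C/C=C(\C)CCC1=C(C)CC[C@H]2C(C)(C)CCC[C@]12C | target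

**Count and risks**

Total step count: 15. Longest linear sequence: 11 steps (steps 1, 2, 4–8 and 12–15, from phenyl vinyl sulfone).

Steps most likely to fail:

Step 5. The H atom may be transferred to the vinyl sulfone or the enone instead of the isopropenyl group. That would lead to simple reduction, or to ring closure of the sulfonyl-stabilised radical onto the isopropenyl CH2 and thus a wrong skeleton. The fallback generates the C4 radical site-specifically from a halide. It sets out from 8: hydrobromination of the isopropenyl group (HBr in AcOH, CH2Cl2, 0 °C; the electron-poor vinyl sulfone should not add HBr) would give (5R,6S)-5-(2-bromopropan-2-yl)-2,6-dimethyl-6-[2-(phenylsulfonyl)prop-2-en-1-yl]cyclohex-2-en-1-one F1. Slow addition of Bu3SnH with AIBN in benzene at 80 °C should then abstract bromine and close ring A by the same 6-endo Giese addition. The fallback comes back to the route at 9.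

Step 7. Oxidative addition and transmetalation may be slow at the tetrasubstituted triflate next to the quaternary C10, so that protodezincation or β-hydride elimination of the alkylzinc takes over. The fallback builds C11 by carbonylation and adds the remaining three carbons by allylic substitution. It sets out from 11: methoxycarbonylation (Pd(OAc)2, dppp, CO, MeOH, Et3N, DMF, 60 °C) would give methyl (4aS,8aS)-2,5,5,8a-tetramethyl-7-(phenylsulfonyl)-3,4,4a,5,6,7,8,8a-octahydronaphthalene-1-carboxylate F2. Reduction with iBu2AlH would give the allylic alcohol [(4aS,8aS)-2,5,5,8a-tetramethyl-7-(phenylsulfonyl)-3,4,4a,5,6,7,8,8a-octahydronaphthalen-1-yl]methanol F3. PBr3 would give the allylic bromide (4aS,8aS)-1-(bromomethyl)-2,5,5,8a-tetramethyl-7-(phenylsulfonyl)-3,4,4a,5,6,7,8,8a-octahydronaphthalene F4. CuI-catalysed SN2 substitution at −78 → 0 °C with [3-(trimethylsilyl)prop-2-yn-1-yl]magnesium bromide F5 (from commercial 3-bromo-1-(trimethylsilyl)prop-1-yne and Mg) should then attack the primary C11, SN2′ attack at the fully substituted C8 being disfavoured. The fallback comes back to the route at 14.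

Step 14. At the aldehyde stage C17 may epimerize or the C15=C16 double bond may migrate into conjugation, and hypochlorous acid may attack the electron-rich C8=C9 alkene and the diene during the chlorite oxidation. The fallback adjusts the oxidation level on the small fragment before the coupling, where no electron-rich alkene is present. It sets out from 20 (and uses 16): desilylation with Bu4NF would give (2R,3E)-4-iodo-2-methylbut-3-en-1-ol F6. Oxidation with CrO3/H2SO4 in acetone at 0 °C (acidic, so enolate formation is avoided) would give (2R,3E)-4-iodo-2-methylbut-3-enoic acid F7. TMSCHN2 would give methyl (2R,3E)-4-iodo-2-methylbut-3-enoate F8. The alkenylalane 21, made from 16 as in step 12 and freed from excess Me3Al under vacuum, would be coupled with F8 under Pd(PPh3)4/ZnCl2 in THF. The fallback comes back to the route at 26.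

**Further compounds**

F1 | step 5 | (5R,6S)-5-(2-bromopropan-2-yl)-2,6-dimethyl-6-[2-(phenylsulfonyl)prop-2-en-1-yl]cyclohex-2-en-1-one | O=C1C(C)=CC[C@@H](C(C)(C)Br)[C@]1(C)CC(=C)S(=O)(=O)c2ccccc2
F2 | step 7 | methyl (4aS,8aS)-2,5,5,8a-tetramethyl-7-(phenylsulfonyl)-3,4,4a,5,6,7,8,8a-octahydronaphthalene-1-carboxylate | COC(=O)C1=C(C)CC[C@H]2C(C)(C)CC(S(=O)(=O)c3ccccc3)C[C@]12C
F3 | step 7 | [(4aS,8aS)-2,5,5,8a-tetramethyl-7-(phenylsulfonyl)-3,4,4a,5,6,7,8,8a-octahydronaphthalen-1-yl]methanol | OCC1=C(C)CC[C@H]2C(C)(C)CC(S(=O)(=O)c3ccccc3)C[C@]12C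
F4 | step 7 | (4aS,8aS)-1-(bromomethyl)-2,5,5,8a-tetramethyl-7-(phenylsulfonyl)-3,4,4a,5,6,7,8,8a-octahydronaphthalene | BrCC1=C(C)CC[C@H]2C(C)(C)CC(S(=O)(=O)c3ccccc3)C[C@]12C
F5 | step 7 | [3-(trimethylsilyl)prop-2-yn-1-yl]magnesium bromide | C[Si](C)(C)C#CC[Mg]Br
F6 | step 14 | (2R,3E)-4-iodo-2-methylbut-3-en-1-ol | OC[C@H](C)/C=C/I
F7 | step 14 | (2R,3E)-4-iodo-2-methylbut-3-enoic acid | OC(=O)[C@H](C)/C=C/I
F8 | step 14 | methyl (2R,3E)-4-iodo-2-methylbut-3-enoate | COC(=O)[C@H](C)/C=C/I
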